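## Retrosynthetic overview

1. The C1 carbinol comes last, by 1,3-anti reduction of a macrocyclic β-hydroxy enone; the ten-membered ring is closed just before by ring-closing metathesis at C4=C5 (C5 vinyl + C4 isopropenyl).
2. The seco-enone comes from a Nozaki–Hiyama–Kishi union at C1–C10 of a bottom Z-alkenyl iodide (C5–C9, lactone, angelate) with a top aldehyde (C1–C4), followed by oxidation. The enone also keeps C9=C10 out of the metathesis.
3. The bottom half comes from diacetone-D-glucose: a 3-C-branched allofuranose supplies C6/C7/C8, an α-iodo-ylide Wittig gives the Z-iodoalkene, and the γ-lactone closes on acetonide hydrolysis. Vinyl, α-methylene and angelate follow.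
4. The top half comes from an Evans chloroacetate aldol with methacrolein, which sets C3.
5. Ring order: γ-lactone first (step 5), ten-membered carbocycle second (step 19).

Assumption: germacrane numbering is used (ring C1–C10, lactone carbons C11–C13, methyl C14 on C10, methyl C15 on C4); the SMILES is read as 1S,3S,6S,7S,8R with 4Z and 9Z ring olefins, a cis-fused 6,12-lactone and an 8-O-angelate [(Z)-2-methylbut-2-enoate].

## Route

Step 1
Reactants: 1 1,2:5,6-di-O-isopropylidene-α-D-glucofuranose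
Product: 3 methyl (3-deoxy-1,2:5,6-di-O-isopropylidene-α-D-ribo-hexofuranos-3-ylidene)acetate (E/Z mixture), via 3-ulose 2 (not isolated)
Conditions: Dess–Martin periodinane, CH2Cl2, rt; then Ph3P=CHCO2Me, rt, one pot
Reagents that add atoms: methyl (triphenylphosphoranylidene)acetate, COC(=O)C=P(c1ccccc1)(c1ccccc1)c1ccccc1
Why: Dess–Martin oxidation gives the strained 3-ulose, which is trapped in the same flask by the stabilised ylide in a Wittig olefination before it can hydrate; the alkene geometry is irrelevant because the next step saturates it.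

Step 2
Reactants: 3 methyl (3-deoxy-1,2:5,6-di-O-isopropylidene-α-D-ribo-hexofuranos-3-ylidene)acetate
Product: 4 3-deoxy-3-C-(2-methoxy-2-oxoethyl)-1,2:5,6-di-O-isopropylidene-α-D-allofuranose
Conditions: H2 (1 atm), 10% Pd/C, EtOAc, rt
Reagents that add atoms: none
Why: Heterogeneous catalytic hydrogenation delivers H2 to the convex β-face of the cis-fused furanose–dioxolane, so the CH2CO2Me branch ends up α (allo, cis to O-2), which sets C7 of the target relative to the sugar-derived C6 and C8.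

Step 3
Reactants: 4 3-deoxy-3-C-(2-methoxy-2-oxoethyl)-1,2:5,6-di-O-isopropylidene-α-D-allofuranose
Product: 6 3-deoxy-3-C-(2-methoxy-2-oxoethyl)-1,2-O-isopropylidene-α-D-ribo-pentodialdo-1,4-furanose, via 5,6-diol 5 (not isolated)
Conditions: H5IO6 (1.3 equiv), EtOAc, rt
Reagents that add atoms: none
Why: Periodic acid in ethyl acetate hydrolyses only the terminal 5,6-acetonide and cleaves the liberated glycol in one pot (glycol cleavage), leaving the 1,2-acetonide, the ester and all three stereocentres untouched.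

Step 4
Reactants: 6 3-deoxy-3-C-(2-methoxy-2-oxoethyl)-1,2-O-isopropylidene-α-D-ribo-pentodialdo-1,4-furanose
Product: 7 (Z)-3,5,6,7-tetradeoxy-6-iodo-3-C-(2-methoxy-2-oxoethyl)-1,2-O-isopropylidene-α-D-ribo-hept-5-enofuranose
Conditions: EtPPh3I, n-BuLi, THF, 0 °C; I2, −78 °C; NaN(SiMe3)2, −20 °C; then 6, −78 °C
Reagents that add atoms: ethyltriphenylphosphonium iodide, CC[P+](c1ccccc1)(c1ccccc1)c1ccccc1.[I-]; iodine, II
Why: Zhao's α-iodoethylidene Wittig olefination (Stork–Zhao type) gives the Z-2-iodo-2-alkene (C8 cis to iodine, methyl trans) at −78 °C, conditions under which the α-alkoxy aldehyde does not epimerise and the ester is not attacked.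

Step 5
Reactants: 7 (Z)-3,5,6,7-tetradeoxy-6-iodo-3-C-(2-methoxy-2-oxoethyl)-1,2-O-isopropylidene-α-D-ribo-hept-5-enofuranose
Product: 9 (Z)-3-C-(carboxymethyl)-3,5,6,7-tetradeoxy-6-iodo-D-ribo-hept-5-enofuranose 2-O-lactone (lactol anomers), via hydroxy ester lactol 8 (not isolated)
Conditions: CF3CO2H/H2O (9:1), 0 °C → rt
Reagents that add atoms: none
Why: Acid hydrolysis of the 1,2-acetonide frees O-2, which lactonises at once onto the cis-disposed ester (acid-catalysed lactonisation), while the other triad oxygen (future O8) stays locked as the furanose ring oxygen, so the lactone can only form on the future O6.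

Step 6
Reactants: 9 (Z)-3-C-(carboxymethyl)-3,5,6,7-tetradeoxy-6-iodo-D-ribo-hept-5-enofuranose 2-O-lactone
Product: 10 (4R,5S)-5-ethenyl-4-[(1S,2Z)-1-hydroxy-3-iodobut-2-en-1-yl]oxolan-2-one
Conditions: Ph3PCH3Br, KN(SiMe3)2, THF, 0 °C; then 9, −78 → 0 °C
Reagents that add atoms: methyltriphenylphosphonium bromide (as its ylide), C[P+](c1ccccc1)(c1ccccc1)c1ccccc1.[Br-]
Why: Wittig methylenation of the ring-opened hydroxy-aldehyde tautomer of the lactol installs the C5 vinyl group and frees the C8 hydroxyl; no stereocentre is formed, and migration of the lactone to O8 is disfavoured because it needs a strained 2,7-dioxabicyclo[2.2.1]heptane ortho ester.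

Step 7
Reactants: 10 (4R,5S)-5-ethenyl-4-[(1S,2Z)-1-hydroxy-3-iodobut-2-en-1-yl]oxolan-2-one
Product: 13 (4R,5S)-5-ethenyl-4-[(1S,2Z)-1-hydroxy-3-iodobut-2-en-1-yl]-3-methylideneoxolan-2-one, via Mannich base 11 (not isolated), via trimethylammonium iodide 12 (not isolated)
Conditions: LiN(iPr)2 (2.2 equiv), THF, −78 °C; CH2=NMe2+ I−, −78 → 0 °C; then MeI, MeOH, rt; then aq. NaHCO3/CH2Cl2
Reagents that add atoms: N,N-dimethylmethyleneiminium iodide (Eschenmoser's salt), C=[N+](C)C.[I-]; iodomethane, CI (stays only in 12)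
Why: Mannich aminomethylation of the lactone enolate (dianion with the C8 alkoxide) with Eschenmoser's salt, N-quaternisation and E1cB elimination give the α-methylene lactone; the transient C11 centre is destroyed in the elimination.

Step 8
Reactants: 14 angelic acid [(2Z)-2-methylbut-2-enoic acid] (2 equiv)
Product: 15 angelic anhydride
Conditions: DCC (0.5 equiv), CH2Cl2, 0 °C → rt; filtration
Reagents that add atoms: none
Why: Carbodiimide dehydration of two molecules of angelic acid gives the symmetric anhydride under neutral conditions that do not isomerise the Z double bond.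

Step 9
Reactants: 13 (4R,5S)-5-ethenyl-4-[(1S,2Z)-1-hydroxy-3-iodobut-2-en-1-yl]-3-methylideneoxolan-2-one; 15 angelic anhydride
Product: 16 (1S,2Z)-1-[(2S,3S)-2-ethenyl-4-methylidene-5-oxooxolan-3-yl]-3-iodobut-2-en-1-yl (2Z)-2-methylbut-2-enoate
Conditions: LiN(SiMe3)2 (1.05 equiv), THF, −78 °C; then 15, −78 → −40 °C
Reagents that add atoms: none
Why: O-acylation of the pre-formed lithium alkoxide with angelic anhydride at −78 °C is a fast kinetic esterification that avoids nucleophilic catalysts, so the angelate stays Z and C8 is untouched (the CIP labels change only because priorities change).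

Step 10
Reactants: 17 (4S)-4-benzyl-1,3-oxazolidin-2-one; 18 chloroacetyl chloride
Product: 19 (4S)-4-benzyl-3-(2-chloroacetyl)-1,3-oxazolidin-2-one
Conditions: n-BuLi, THF, −78 °C; then 18
Reagents that add atoms: none
Why: N-acylation of the lithiated Evans oxazolidinone with the acid chloride.

Step 11
Reactants: 19 (4S)-4-benzyl-3-(2-chloroacetyl)-1,3-oxazolidin-2-one; 20 methacrolein (2-methylprop-2-enal)
Product: 21 (4S)-4-benzyl-3-[(2S,3R)-2-chloro-3-hydroxy-4-methylpent-4-enoyl]-1,3-oxazolidin-2-one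
Conditions: Bu2BOTf, i-Pr2NEt, Et2O/CH2Cl2, −78 → 0 °C; then 20, −78 °C; aqueous work-up
Reagents that add atoms: none
Why: Evans syn-aldol reaction: the Z-boron enolate adds through a Zimmerman–Traxler chair, the (S)-benzyl auxiliary fixes the carbinol centre that becomes C3 (S) of the target, and the α-chlorine gives much higher selectivity than a plain acetate aldol.

Step 12
Reactants: 21 (4S)-4-benzyl-3-[(2S,3R)-2-chloro-3-hydroxy-4-methylpent-4-enoyl]-1,3-oxazolidin-2-one
Product: 22 (4S)-4-benzyl-3-[(3S)-3-hydroxy-4-methylpent-4-enoyl]-1,3-oxazolidin-2-one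
Conditions: Zn dust, AcOH, THF, rt
Reagents that add atoms: none
Why: Reductive dechlorination with zinc in acetic acid removes the α-chlorine (zinc enolate protonated in situ) without touching the carbinol centre or the alkene.

Step 13
Reactants: 22 (4S)-4-benzyl-3-[(3S)-3-hydroxy-4-methylpent-4-enoyl]-1,3-oxazolidin-2-one
Product: 23 (4S)-4-benzyl-3-[(3S)-4-methyl-3-(triethylsilyloxy)pent-4-enoyl]-1,3-oxazolidin-2-one
Conditions: Et3SiCl, imidazole, CH2Cl2, 0 °C
Reagents that add atoms: chlorotriethylsilane, CC[Si](Cl)(CC)CC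
Why: Silylation of the secondary alcohol; the triethylsilyl ether survives the reduction, the oxidations and the Cr/Ni coupling that follow.

Step 14
Reactants: 23 (4S)-4-benzyl-3-[(3S)-4-methyl-3-(triethylsilyloxy)pent-4-enoyl]-1,3-oxazolidin-2-one
Product: 24 (3S)-4-methyl-3-(triethylsilyloxy)pent-4-en-1-ol
Conditions: LiBH4, Et2O, MeOH (1 equiv), 0 °C
Reagents that add atoms: none
Why: Reductive cleavage of the imide with lithium borohydride gives the primary alcohol and returns the auxiliary.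

Step 15
Reactants: 24 (3S)-4-methyl-3-(triethylsilyloxy)pent-4-en-1-ol
Product: 25 (3S)-4-methyl-3-(triethylsilyloxy)pent-4-enal
Conditions: Dess–Martin periodinane, NaHCO3, CH2Cl2, rt
Reagents that add atoms: none
Why: Dess–Martin oxidation of the primary alcohol to the β-silyloxy aldehyde under buffered conditions that avoid β-elimination.

Step 16
Reactants: 16 (1S,2Z)-1-[(2S,3S)-2-ethenyl-4-methylidene-5-oxooxolan-3-yl]-3-iodobut-2-en-1-yl (2Z)-2-methylbut-2-enoate; 25 (3S)-4-methyl-3-(triethylsilyloxy)pent-4-enal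
Product: 26 (1R,2Z,4RS,6S)-1-[(2S,3S)-2-ethenyl-4-methylidene-5-oxooxolan-3-yl]-4-hydroxy-3,7-dimethyl-6-(triethylsilyloxy)octa-2,7-dien-1-yl (2Z)-2-methylbut-2-enoate
Conditions: CrCl2 (6 equiv), NiCl2 (2 mol %), DMSO, rt
Reagents that add atoms: none
Why: Nozaki–Hiyama–Kishi coupling: the alkenylchromium formed from the Z-iodide (geometry retained) adds chemoselectively to the aldehyde in the presence of the lactone, the ester and the exo-methylene group; the C1 epimer ratio is irrelevant because C1 is oxidised next.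

Step 17
Reactants: 26 (C1-epimeric allylic alcohols)
Product: 27 (1R,2Z,6S)-1-[(2S,3S)-2-ethenyl-4-methylidene-5-oxooxolan-3-yl]-3,7-dimethyl-4-oxo-6-(triethylsilyloxy)octa-2,7-dien-1-yl (2Z)-2-methylbut-2-enoate
Conditions: Dess–Martin periodinane, NaHCO3, CH2Cl2, 0 °C
Reagents that add atoms: none
Why: Dess–Martin oxidation of the allylic alcohol erases the C1 mixture and turns C9=C10 into a conjugated, electron-poor trisubstituted enone that does not take part in the later metathesis (an ordinary trisubstituted olefin there would cyclise with the C5 vinyl to a cyclopentene).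

Step 18
Reactants: 27 (silyl ether enone)
Product: 28 (1R,2Z,6S)-1-[(2S,3S)-2-ethenyl-4-methylidene-5-oxooxolan-3-yl]-6-hydroxy-3,7-dimethyl-4-oxoocta-2,7-dien-1-yl (2Z)-2-methylbut-2-enoate
Conditions: HF·pyridine, pyridine, THF, 0 °C
Reagents that add atoms: none
Why: Buffered fluoride desilylation frees the C3 hydroxyl, which is needed to ease metathesis at the neighbouring isopropenyl group and to direct the final reduction.

Step 19
Reactants: 28 (β-hydroxy enone triene)
Product: 29 (3aS,4R,5Z,9S,10Z,11aS)-9-hydroxy-6,10-dimethyl-3-methylidene-2,7-dioxo-2,3,3a,4,7,8,9,11a-octahydrocyclodeca[b]furan-4-yl (2Z)-2-methylbut-2-enoate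
Conditions: second-generation Hoveyda–Grubbs catalyst, RuCl2(SIMes)(=CH-C6H4-2-OiPr) (15 mol %), 1,4-benzoquinone (20 mol %), toluene (1 mM), 80 °C
Reagents that add atoms: none
Why: Ring-closing metathesis between the C5 vinyl and the C4 isopropenyl groups closes the ten-membered ring with loss of ethene; the ring (a cis,cis-cyclodeca-1,6-diene) enforces the Z geometry of the new trisubstituted olefin, and the enone, angelate and exo-methylene olefins are too electron-poor or hindered to compete.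

Step 20
Reactants: 29 (macrocyclic β-hydroxy enone)
Product: 30 (3aS,4R,5Z,7S,9S,10Z,11aS)-7,9-dihydroxy-6,10-dimethyl-3-methylidene-2-oxo-2,3,3a,4,7,8,9,11a-octahydrocyclodeca[b]furan-4-yl (2Z)-2-methylbut-2-enoate (target)
Conditions: Me4NBH(OAc)3, MeCN/AcOH (1:1), −30 °C
Reagents that add atoms: none
Why: Evans–Saksena reduction: the C3 hydroxyl binds the triacetoxyborohydride and delivers hydride intramolecularly through a chair transition state, giving the 1,3-anti diol and so C1 (S), without conjugate reduction of the unsaturated esters.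

## Compound list

1 | 1,2:5,6-di-O-isopropylidene-α-D-glucofuranose | O[C@@H]1[C@H]2OC(C)(C)O[C@H]2O[C@@H]1[C@H]1COC(C)(C)O1 | starting material
2 | 1,2:5,6-di-O-isopropylidene-α-D-ribo-hexofuranos-3-ulose | O=C1[C@H]2OC(C)(C)O[C@H]2O[C@@H]1[C@H]1COC(C)(C)O1 | intermediate (not isolated)
3 | methyl (3-deoxy-1,2:5,6-di-O-isopropylidene-α-D-ribo-hexofuranos-3-ylidene)acetate (E/Z mixture) | COC(=O)C=C1[C@H]2OC(C)(C)O[C@H]2O[C@@H]1[C@H]1COC(C)(C)O1 | intermediate
4 | 3-deoxy-3-C-(2-methoxy-2-oxoethyl)-1,2:5,6-di-O-isopropylidene-α-D-allofuranose | COC(=O)C[C@H]1[C@H]2OC(C)(C)O[C@H]2O[C@@H]1[C@H]1COC(C)(C)O1 | intermediate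
5 | 3-deoxy-3-C-(2-methoxy-2-oxoethyl)-1,2-O-isopropylidene-α-D-allofuranose (5,6-diol) | COC(=O)C[C@H]1[C@H]2OC(C)(C)O[C@H]2O[C@@H]1[C@H](O)CO | intermediate (not isolated)
6 | 3-deoxy-3-C-(2-methoxy-2-oxoethyl)-1,2-O-isopropylidene-α-D-ribo-pentodialdo-1,4-furanose | COC(=O)C[C@H]1[C@H]2OC(C)(C)O[C@H]2O[C@@H]1C=O | intermediate
7 | (Z)-3,5,6,7-tetradeoxy-6-iodo-3-C-(2-methoxy-2-oxoethyl)-1,2-O-isopropylidene-α-D-ribo-hept-5-enofuranose | COC(=O)C[C@H]1[C@H]2OC(C)(C)O[C@H]2O[C@@H]1/C=C(/C)I | intermediate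
8 | (Z)-3,5,6,7-tetradeoxy-6-iodo-3-C-(2-methoxy-2-oxoethyl)-D-ribo-hept-5-enofuranose (hydroxy ester lactol, anomers) | COC(=O)C[C@H]1[C@@H](O)C(O)O[C@@H]1/C=C(/C)I | intermediate (not isolated)
9 | (Z)-3-C-(carboxymethyl)-3,5,6,7-tetradeoxy-6-iodo-D-ribo-hept-5-enofuranose 2-O-lactone (cis-fused furo[3,4-b]furan-2-one lactol, anomers) | O=C1C[C@H]2[C@@H](O1)C(O)O[C@@H]2/C=C(/C)I | intermediate
10 | (4R,5S)-5-ethenyl-4-[(1S,2Z)-1-hydroxy-3-iodobut-2-en-1-yl]oxolan-2-one | O=C1C[C@H]([C@H](O)/C=C(/C)I)[C@H](C=C)O1 | intermediate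
11 | 3-[(dimethylamino)methyl] derivative of 10 (Mannich base, C3 epimers) | O=C1C(CN(C)C)[C@H]([C@H](O)/C=C(/C)I)[C@H](C=C)O1 | intermediate (not isolated)
12 | 3-[(trimethylammonio)methyl] derivative of 10, iodide | O=C1C(C[N+](C)(C)C)[C@H]([C@H](O)/C=C(/C)I)[C@H](C=C)O1.[I-] | intermediate (not isolated)
13 | (4R,5S)-5-ethenyl-4-[(1S,2Z)-1-hydroxy-3-iodobut-2-en-1-yl]-3-methylideneoxolan-2-one | O=C1C(=C)[C@H]([C@H](O)/C=C(/C)I)[C@H](C=C)O1 | intermediate
14 | angelic acid, (2Z)-2-methylbut-2-enoic acid | C/C=C(/C)C(=O)O | starting material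
15 | angelic anhydride, (2Z)-2-methylbut-2-enoic anhydride | C/C=C(/C)C(=O)OC(=O)/C(C)=C\C | intermediate
16 | (1S,2Z)-1-[(2S,3S)-2-ethenyl-4-methylidene-5-oxooxolan-3-yl]-3-iodobut-2-en-1-yl (2Z)-2-methylbut-2-enoate | O=C1C(=C)[C@H]([C@H](OC(=O)/C(C)=C\C)/C=C(/C)I)[C@H](C=C)O1 | intermediate
17 | (4S)-4-benzyl-1,3-oxazolidin-2-one | O=C1OC[C@H](Cc2ccccc2)N1 | starting material
18 | chloroacetyl chloride | ClCC(Cl)=O | starting material
19 | (4S)-4-benzyl-3-(2-chloroacetyl)-1,3-oxazolidin-2-one | ClCC(=O)N1[C@@H](Cc2ccccc2)COC1=O | intermediate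
20 | methacrolein, 2-methylprop-2-enal | CC(=C)C=O | starting material
21 | (4S)-4-benzyl-3-[(2S,3R)-2-chloro-3-hydroxy-4-methylpent-4-enoyl]-1,3-oxazolidin-2-one | C=C(C)[C@@H](O)[C@H](Cl)C(=O)N1[C@@H](Cc2ccccc2)COC1=O | intermediate
22 | (4S)-4-benzyl-3-[(3S)-3-hydroxy-4-methylpent-4-enoyl]-1,3-oxazolidin-2-one | C=C(C)[C@@H](O)CC(=O)N1[C@@H](Cc2ccccc2)COC1=O | intermediate
23 | (4S)-4-benzyl-3-[(3S)-4-methyl-3-(triethylsilyloxy)pent-4-enoyl]-1,3-oxazolidin-2-one | C=C(C)[C@@H](O[Si](CC)(CC)CC)CC(=O)N1[C@@H](Cc2ccccc2)COC1=O | intermediate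
24 | (3S)-4-methyl-3-(triethylsilyloxy)pent-4-en-1-ol | C=C(C)[C@@H](O[Si](CC)(CC)CC)CCO | intermediate
25 | (3S)-4-methyl-3-(triethylsilyloxy)pent-4-enal | C=C(C)[C@@H](O[Si](CC)(CC)CC)CC=O | intermediate
26 | (1R,2Z,4RS,6S)-1-[(2S,3S)-2-ethenyl-4-methylidene-5-oxooxolan-3-yl]-4-hydroxy-3,7-dimethyl-6-(triethylsilyloxy)octa-2,7-dien-1-yl (2Z)-2-methylbut-2-enoate | O=C1C(=C)[C@H]([C@H](OC(=O)/C(C)=C\C)/C=C(/C)C(O)C[C@H](O[Si](CC)(CC)CC)C(C)=C)[C@H](C=C)O1 | intermediate
27 | (1R,2Z,6S)-1-[(2S,3S)-2-ethenyl-4-methylidene-5-oxooxolan-3-yl]-3,7-dimethyl-4-oxo-6-(triethylsilyloxy)octa-2,7-dien-1-yl (2Z)-2-methylbut-2-enoate | O=C1C(=C)[C@H]([C@H](OC(=O)/C(C)=C\C)/C=C(/C)C(=O)C[C@H](O[Si](CC)(CC)CC)C(C)=C)[C@H](C=C)O1 | intermediate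
28 | (1R,2Z,6S)-1-[(2S,3S)-2-ethenyl-4-methylidene-5-oxooxolan-3-yl]-6-hydroxy-3,7-dimethyl-4-oxoocta-2,7-dien-1-yl (2Z)-2-methylbut-2-enoate | O=C1C(=C)[C@H]([C@H](OC(=O)/C(C)=C\C)/C=C(/C)C(=O)C[C@H](O)C(C)=C)[C@H](C=C)O1 | intermediate
29 | (3aS,4R,5Z,9S,10Z,11aS)-9-hydroxy-6,10-dimethyl-3-methylidene-2,7-dioxo-2,3,3a,4,7,8,9,11a-octahydrocyclodeca[b]furan-4-yl (2Z)-2-methylbut-2-enoate | C=C1C(=O)O[C@H]2/C=C(/C)[C@@H](O)CC(=O)/C(C)=C\[C@@H](OC(=O)/C(C)=C\C)[C@@H]12 | intermediate
30 | (3aS,4R,5Z,7S,9S,10Z,11aS)-7,9-dihydroxy-6,10-dimethyl-3-methylidene-2-oxo-2,3,3a,4,7,8,9,11a-octahydrocyclodeca[b]furan-4-yl (2Z)-2-methylbut-2-enoate | C=C1C(=O)O[C@H]2/C=C(/C)[C@@H](O)C[C@H](O)/C(C)=C\[C@@H](OC(=O)/C(C)=C\C)[C@@H]12 | target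

## Step count and risks

Total step count: 20. Longest linear sequence: 13 steps (1 → 30 through steps 1–7, 9 and 16–20). The top half (steps 10–15) and the anhydride (step 8) run in parallel.

The three steps most likely to fail:

Step 6 (lactol methylenation beside a γ-lactone). The basic ylide may attack the lactone, epimerise C6 through the open α-acyloxy aldehyde, or let the lactone drift to O8. Fallback, from 9 and back at 10: open the lactol under acid instead of base. Propane-1,3-dithiol with BF3·OEt2 in CH2Cl2 at −20 °C converts 9 into the dithiane lactone F1. Its C8 hydroxyl is capped with Et3SiOTf/2,6-lutidine to give the silyl ether F2. MeI/CaCO3 in aqueous MeCN releases the aldehyde F3, which is methylenated without base by Zn/CH2I2/TiCl4 (Takai–Lombardo) to the vinyl lactone silyl ether F4. HF·pyridine then returns 10.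

Step 19 (ring-closing metathesis to a ten-membered ring with a trisubstituted olefin). The ring may close slowly, the seco-triene may oligomerise, or the free allylic alcohol may isomerise through Ru–H species. Fallback, from 27 and back at 29: change the order of events and cyclise the silyl ether itself. Metathesis of 27 under high dilution gives the macrocyclic silyl ether F5; this substrate has no free allylic alcohol and a different rotamer bias at C3. HF·pyridine then gives 29.

Step 20 (hydroxyl-directed reduction inside the macrocycle). The ring conformation may override the chair delivery and give the 1,3-syn diol or a mixture. Fallback, from 29 and back at 30: switch from substrate-directed to reagent-controlled reduction. Silylation of the C3 hydroxyl (t-BuMe2SiOTf, 2,6-lutidine) gives the silyl ether F6. Reduction of the enone with (R)-2-methyl-CBS-oxazaborolidine and BH3·SMe2 gives the C1 (S) alcohol F7. HF·pyridine then gives 30.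

Further compounds

F1 | step 6 | 5-(1,3-dithian-2-yl)-4-[(1S,2Z)-1-hydroxy-3-iodobut-2-en-1-yl]oxolan-2-one (ring centres arranged as in 10) | O=C1C[C@H]([C@H](O)/C=C(/C)I)[C@H](C2SCCCS2)O1
F2 | step 6 | triethylsilyl ether of F1 at the side-chain hydroxyl | O=C1C[C@H]([C@H](O[Si](CC)(CC)CC)/C=C(/C)I)[C@H](C2SCCCS2)O1
F3 | step 6 | 3-[(1S,2Z)-3-iodo-1-(triethylsilyloxy)but-2-en-1-yl]-5-oxooxolane-2-carbaldehyde (ring centres arranged as in 10) | O=C1C[C@H]([C@H](O[Si](CC)(CC)CC)/C=C(/C)I)[C@H](C=O)O1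
F4 | step 6 | triethylsilyl ether of 10 | O=C1C[C@H]([C@H](O[Si](CC)(CC)CC)/C=C(/C)I)[C@H](C=C)O1
F5 | step 19 | 9-O-triethylsilyl ether of 29 | C=C1C(=O)O[C@H]2/C=C(/C)[C@@H](O[Si](CC)(CC)CC)CC(=O)/C(C)=C\[C@@H](OC(=O)/C(C)=C\C)[C@@H]12
F6 | step 20 | 9-O-tert-butyldimethylsilyl ether of 29 | C=C1C(=O)O[C@H]2/C=C(/C)[C@@H](O[Si](C)(C)C(C)(C)C)CC(=O)/C(C)=C\[C@@H](OC(=O)/C(C)=C\C)[C@@H]12
F7 | step 20 | 9-O-tert-butyldimethylsilyl ether of 30 | C=C1C(=O)O[C@H]2/C=C(/C)[C@@H](O[Si](C)(C)C(C)(C)C)C[C@H](O)/C(C)=C\[C@@H](OC(=O)/C(C)=C\C)[C@@H]12
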